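(The earlier runs and the new flask come from a simulation from invented constants; noise was put on by code.)

What stayed constant across the grey, green and violet runs was the monomer that stayed out of the chains. Averaging the last two readings of each run, I found the charge minus the monomer in chains to be 0.0684 M in grey, 0.0696 M in green and 0.0701 M in violet. I carried the green figure as the ceiling concentration, the monomer a flask keeps outside its chains across these charges; it is a reading of the charge minus the monomer in chains, in whatever form that remainder stands, with the scatter of the readings in it.

| setting | grey | green | violet | north | north-west |
|---|---|---|---|---|---|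
| free monomer | 0.089 M | 0.11 M | 0.13 M | 0.10 M | 0.15 M |
| initiator | 10 mM | 10 mM | 10 mM | 10 mM | 10 mM |
| impurity | 3.4 mM | 3.4 mM | 3.4 mM | 3.4 mM | 3.4 mM |
| remark | run made earlier | run made earlier | run made earlier |  |  |
| time |  |  |  | 6.0 d | 6.0 d |

| run | time / d | monomer in chains / % |
|---|---|---|
| grey | 0.625 | 26.5 |
| grey | 1.25 | 23.0 |
| grey | 1.67 | 26.0 |
| grey | 2.50 | 23.9 |
| grey | 3.00 | 22.4 |
| green | 0.250 | 32.3 |
| green | 0.417 | 39.5 |
| green | 0.833 | 39.4 |
| green | 1.67 | 36.7 |
| green | 3.00 | 36.7 |
| violet | 0.250 | 41.0 |
| violet | 0.417 | 46.7 |
| violet | 0.833 | 45.8 |
| violet | 1.67 | 43.5 |
| violet | 3.00 | 48.6 |

(readings scatter by 1 percentage point)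

- the average divides the monomer in chains by the number of chains begun, living and dead together
- the earlier runs do not show the number of chains; that part of a forecast is a guess

- which of the two ends with the longer chains by the average number of monomer units in a chain (chains begun, living or dead) ("neither" if they lie within 10%) (north / north-west / neither)
- average number of monomer units in a chain (chains begun, living or dead) at the end, north
- average number of monomer units in a chain (chains begun, living or dead) at the end, north-west

I built the two new flasks up one process at a time. With the main step by itself, every unit of charged monomer ending in chains and each initiator beginning one chain, the length is the charge over the initiator: 10.0 for north and 15.0 for north-west. Adding the back step, chains shedding monomer, replaces the charge by the charge minus the ceiling, 0.0304 M in north and 0.0804 M in north-west, and the lengths fall to 3.04 and 8.04.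

Adding the impurity, I took it that each impurity destroys one initiator before that initiator begins a chain. This was my own guess, since the runs show no chain count, and it leaves 6.60 mM of chains begun. The lengths rise to 4.60 and 12.2. For the rest, the average counts living and dead chains together, so a chain's death leaves the divisor as it was. The green run read 36.7% at 1.67 d and 36.7% at 3.00 d, so I placed 6.0 d on the same plateau. I expected north-west to be longer than north.

The forecast also named north-west, with 3.4 for north and 8.8 for north-west. It leaned to the other reading, that “the impurity merely kills some”, and its lengths stand below mine. We part on the divisor.

The flask gave north-west, with 4.52 in north and 11.8 in north-west. Spent initiator B stood at 0.00340 M in north at 6.00 d, with initiator at 0% of its charge. The ceiling reckons 53.6% of the north-west charge into chains, and north-west held 52.1% there at 6.00 d.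

    free monomer + initiator → living end + monomer in chains (k = 0.00270 M⁻¹ s⁻¹)
    free monomer + living end → monomer in chains + living end, rate k2*[living end]*[free monomer] (k = 0.0140 M⁻¹ s⁻¹)
    monomer in chains + living end → free monomer + living end, rate k3*[living end] as long as [monomer in chains] is above zero (k = 8.90 × 10⁻⁴ s⁻¹)
    living end + monomer in chains → dead end A (k = 3.80 × 10⁻⁴ M⁻¹ s⁻¹)
    initiator + impurity → spent initiator B (k = 5.40 M⁻¹ s⁻¹)

The neighbour of north-west charged with 0.037 M of free monomer stands below the ceiling, so the reckoning gives it no monomer to put into chains. Computed, that neighbour kept 99.9% of its charge as free monomer, and its length was 0.00211.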